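**Plan**

1. Retrosynthetic cuts: the side chain is traced back, through C-beta–H and C-alpha–O, to an oxirane across C-alpha/C-beta. The oxirane comes from the C-alpha=C-beta alkene, and the alkene from a dihydrobenzofuran-5-carbaldehyde plus an arylacetic acid. The dihydrobenzofuran is cut at C3–C3a (flavanone ring contraction) and the flavanone at C2–aryl.
2. Enabling feature: the carbinol carbon C-alpha, the aryl-bearing C-beta and the CH2OH on C-beta are the two alkene carbons and the hydroxymethyl group of an (E)-2,3-diarylallylic alcohol, the substrate class of the titanium tartrate epoxidation.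
3. Forward order: pyranone ring of a chromone, flavanone, contraction to the dihydrofuran ring, formylation, Perkin condensation joining the third aryl unit, temporary oxirane, hydrogenolytic opening with debenzylation, deacetylation.
4. Stereochemistry: C2 from a rhodium/chiral diene conjugate addition; C3 trans from the ring contraction; C-alpha and C-beta together from the tartrate-controlled epoxidation of the E alkene, then inversion at C-beta when its benzylic C–O bond is cleaved on palladium.

Key step: step 9

Remark 1: Ar = 4-(benzyloxy)-3-methoxyphenyl throughout.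
Remark 2 (assumption): the S,S antipode of the diene ligand in step 3 is assigned by analogy with cyclohex-2-enone, where the R,R ligand gives the R adduct and the same face would give the unwanted R flavanone; if chromones respond in the opposite sense, the R,R ligand is used.

**Step 1**
Reactants: 1 1-(2-hydroxy-3-methoxyphenyl)ethanone
Product: 2 1-(5-bromo-2-hydroxy-3-methoxyphenyl)ethanone
Conditions: NBS, MeCN, 0 → 20 °C
Reagents that add atoms: N-bromosuccinimide, O=C1CCC(=O)N1Br
Why: Electrophilic aromatic bromination goes to C5, the only open position para to the phenol and meta to the acetyl group, which places the handle for the later formyl group.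

**Step 2**
Reactants: 2 1-(5-bromo-2-hydroxy-3-methoxyphenyl)ethanone
Product: 4 6-bromo-8-methoxy-4H-chromen-4-one, via enaminone 3 (not isolated)
Conditions: Me2NCH(OMe)2, toluene, 100 °C; then conc. HCl, CH2Cl2, 40 °C
Reagents that add atoms: N,N-dimethylformamide dimethyl acetal, COC(OC)N(C)C
Why: Enaminone route to chromones: condensation at the methyl ketone, then acid-promoted addition of the phenol to the enaminone with loss of dimethylamine closes the pyranone ring.

**Step 3**
Reactants: 4 6-bromo-8-methoxy-4H-chromen-4-one; 5 Ar-boronic acid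
Product: 6 (2S)-2-Ar-6-bromo-8-methoxy-2,3-dihydro-4H-chromen-4-one
Conditions: [RhCl(C2H4)2]2 (2.5 mol %), (1S,4S)-2,5-diphenylbicyclo[2.2.2]octa-2,5-diene (5.5 mol %), aq. K3PO4 (20 mol %), toluene, 40 °C
Reagents that add atoms: none
Why: Rhodium-catalysed asymmetric 1,4-addition of an arylboronic acid to an enone (Hayashi–Miyaura reaction), a reaction established for chromones; the aryl group passes from the monovalent rhodium–diene complex to one face of C2 and sets the S centre, and the aryl bromide is inert to this catalyst.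

**Step 4**
Reactants: 6 (2S)-flavanone
Product: 7 methyl (2S,3S)-2-Ar-5-bromo-7-methoxy-2,3-dihydro-1-benzofuran-3-carboxylate (2,3-trans)
Conditions: PhI(OAc)2, H2SO4 (cat.), HC(OMe)3, 20 °C; aq. NaHCO3
Reagents that add atoms: trimethyl orthoformate, COC(OC)OC; water, O
Why: Oxidative ring contraction of a flavanone by a trivalent iodine reagent: the enol ether formed in the orthoester is iodinated at C3, the ring A carbon migrates from C4 to C3 with loss of iodobenzene and the dialkoxycarbenium ion ends as the methyl ester, so that C2 is untouched and C3 takes the trans arrangement, which is also the thermodynamically preferred one.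

**Step 5**
Reactants: 7 trans methyl ester
Product: 8 [(2S,3R)-2-Ar-5-bromo-7-methoxy-2,3-dihydro-1-benzofuran-3-yl]methanol
Conditions: LiBH4, THF–MeOH, 0 → 20 °C
Reagents that add atoms: none
Why: Chemoselective hydride reduction of the ester to the primary alcohol leaves the aryl bromide and benzyl ether alone; no stereocentre is touched, and the C3 descriptor changes from S to R only through the priority change.

**Step 6**
Reactants: 8 bromo alcohol
Product: 10 (2S,3R)-2-Ar-3-(hydroxymethyl)-7-methoxy-2,3-dihydro-1-benzofuran-5-carbaldehyde, via dilithio species 9 (not isolated)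
Conditions: n-BuLi (2.3 equiv), THF, −78 °C; DMF, −78 → 0 °C; aq. NH4Cl
Reagents that add atoms: N,N-dimethylformamide, CN(C)C=O
Why: Deprotonation of the alcohol and bromine–lithium exchange, then formylation of the aryllithium with DMF (Bouveault aldehyde synthesis); exchange at −78 °C is faster than deprotonation at the benzylic positions.

**Step 7**
Reactants: 10 hydroxy aldehyde; 11 Ar-acetic acid
Product: 13 (2E)-3-[(2S,3R)-3-(acetoxymethyl)-2-Ar-7-methoxy-2,3-dihydro-1-benzofuran-5-yl]-2-Ar-prop-2-enoic acid, via O-acetyl aldehyde 12 (not isolated)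
Conditions: Ac2O, Et3N, 120 °C; then H2O, 80 °C; dil. HCl
Reagents that add atoms: acetic anhydride, CC(=O)OC(C)=O
Why: Perkin condensation of an arylacetic acid: the enolate of its mixed anhydride adds to the aldehyde and acetate is eliminated to give the E acid, in which carboxyl lies trans to the benzofuranyl group and the two aryl groups are cis (the geometry reliably formed in 2,3-diarylacrylic acid syntheses), while the same medium acetylates and thereby protects the primary alcohol.

**Step 8**
Reactants: 13 (E)-acrylic acid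
Product: 15 [(2S,3R)-2-Ar-5-[(1E)-2-Ar-3-hydroxyprop-1-en-1-yl]-7-methoxy-2,3-dihydro-1-benzofuran-3-yl]methyl acetate, via mixed carbonic anhydride 14 (not isolated)
Conditions: i-BuOCOCl, N-methylmorpholine, THF, −15 °C; NaBH4, H2O, 0 °C
Reagents that add atoms: none
Why: Reduction of a carboxylic acid through its mixed carbonic anhydride with NaBH4, as practised on cinnamic acids, delivers hydride twice to the activated acyl carbon and gives the allylic alcohol without touching the acetate or the alkene geometry.

**Step 9**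
Reactants: 15 (E)-2,3-diarylallylic alcohol
Product: 16 [(2S,3R)-2-Ar-5-[(2R,3R)-3-Ar-3-(hydroxymethyl)oxiran-2-yl]-7-methoxy-2,3-dihydro-1-benzofuran-3-yl]methyl acetate
Conditions: Ti(OiPr)4 (0.2 equiv), D-(−)-diethyl tartrate (0.26 equiv), t-BuOOH (2 equiv), 4 Å MS, CH2Cl2, −25 °C; sat. aq. Na2SO4 work-up
Reagents that add atoms: tert-butyl hydroperoxide, CC(C)(C)OO
Why: Katsuki–Sharpless asymmetric epoxidation: the allylic alcohol and the hydroperoxide exchange onto the dimeric tetravalent titanium tartrate, and the activated peroxide oxygen is handed to the alkene held through its own alkoxide. The closest known case is the epoxidation of (E)-2,3-diphenylprop-2-en-1-ol, which has the same substitution pattern (aryl geminal to the carbinol carbon, aryl trans to it, hydrogen cis) and belongs to the fast, highly selective substrate class. The oxirane closes in one concerted oxygen-atom transfer that forms the C-alpha–O and C-beta–O bonds on the same face (syn [2+1] addition), so no open intermediate can rotate. The absolute configuration of both centres comes from the tartrate, D-(−)-diethyl tartrate being the antipode that leads to the 2R,3R oxirane (L-(+)-tartrate gives 2S,3S oxiranes from E-cinnamyl-type alcohols), and their relative configuration from the E geometry fixed in step 7. The step needs reagent-controlled face selectivity and survival of an acid-sensitive, doubly benzylic oxirane: the existing stereocentres are remote from the alkene and should not compete with the catalyst, while substoichiometric titanium with molecular sieves, low temperature and a neutral work-up limit titanium-promoted opening of the product.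

**Step 10**
Reactants: 16 epoxy alcohol
Product: 18 [(2S,3R)-5-[(1S,2R)-1,3-dihydroxy-2-(4-hydroxy-3-methoxyphenyl)propyl]-2-(4-hydroxy-3-methoxyphenyl)-7-methoxy-2,3-dihydro-1-benzofuran-3-yl]methyl acetate, via dibenzyl ether diol 17 (not isolated)
Conditions: H2 (1 atm), 10% Pd/C, NaHCO3, EtOAc–EtOH, −30 °C, then 20 °C
Reagents that add atoms: none
Why: Palladium-catalysed hydrogenolysis cleaves the benzylic C–O bond at the fully substituted, more cation-stabilising C-beta with inversion (the established course for 2-aryl-2-alkyloxiranes on palladium), so that H enters anti to the retained C-alpha oxygen and the syn (1S,2R) diol results, and on warming the same catalyst removes both benzyl ethers while the more slowly reacting benzylic alcohol and dihydrofuran ring are kept by stopping at the calculated hydrogen uptake.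

**Step 11**
Reactants: 18 monoacetate
Product: 19 (1S,2R)-1-[(2S,3R)-2-(4-hydroxy-3-methoxyphenyl)-3-(hydroxymethyl)-7-methoxy-2,3-dihydro-1-benzofuran-5-yl]-2-(4-hydroxy-3-methoxyphenyl)propane-1,3-diol
Conditions: K2CO3 (cat.), MeOH, 0 → 20 °C, argon
Reagents that add atoms: none
Why: Base-catalysed transesterification (Zemplén-type methanolysis) removes the acetate without affecting any stereocentre.

**Compound list**

1 | 1-(2-hydroxy-3-methoxyphenyl)ethanone | CC(=O)c1cccc(OC)c1O | starting material
2 | 1-(5-bromo-2-hydroxy-3-methoxyphenyl)ethanone | CC(=O)c1cc(Br)cc(OC)c1O | intermediate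
3 | (E)-1-(5-bromo-2-hydroxy-3-methoxyphenyl)-3-(dimethylamino)prop-2-en-1-one | CN(C)/C=C/C(=O)c1cc(Br)cc(OC)c1O | intermediate (not isolated)
4 | 6-bromo-8-methoxy-4H-chromen-4-one | COc1cc(Br)cc2c1occc2=O | intermediate
5 | [4-(benzyloxy)-3-methoxyphenyl]boronic acid | COc1cc(B(O)O)ccc1OCc1ccccc1 | starting material
6 | (2S)-2-Ar-6-bromo-8-methoxy-2,3-dihydro-4H-chromen-4-one | O=C1C[C@@H](c2ccc(OCc3ccccc3)c(OC)c2)Oc2c(OC)cc(Br)cc12 | intermediate
7 | methyl (2S,3S)-2-Ar-5-bromo-7-methoxy-2,3-dihydro-1-benzofuran-3-carboxylate | COc1cc([C@H]2Oc3c(OC)cc(Br)cc3[C@@H]2C(=O)OC)ccc1OCc1ccccc1 | intermediate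
8 | [(2S,3R)-2-Ar-5-bromo-7-methoxy-2,3-dihydro-1-benzofuran-3-yl]methanol | COc1cc([C@H]2Oc3c(OC)cc(Br)cc3[C@@H]2CO)ccc1OCc1ccccc1 | intermediate
9 | lithium alkoxide of 8 carrying lithium in place of bromine at C5 | COc1cc([C@H]2Oc3c(OC)cc([Li])cc3[C@@H]2CO[Li])ccc1OCc1ccccc1 | intermediate (not isolated)
10 | (2S,3R)-2-Ar-3-(hydroxymethyl)-7-methoxy-2,3-dihydro-1-benzofuran-5-carbaldehyde | COc1cc([C@H]2Oc3c(OC)cc(C=O)cc3[C@@H]2CO)ccc1OCc1ccccc1 | intermediate
11 | [4-(benzyloxy)-3-methoxyphenyl]acetic acid | COc1cc(CC(=O)O)ccc1OCc1ccccc1 | starting material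
12 | [(2S,3R)-2-Ar-5-formyl-7-methoxy-2,3-dihydro-1-benzofuran-3-yl]methyl acetate | COc1cc([C@H]2Oc3c(OC)cc(C=O)cc3[C@@H]2COC(C)=O)ccc1OCc1ccccc1 | intermediate (not isolated)
13 | (2E)-3-[(2S,3R)-3-(acetoxymethyl)-2-Ar-7-methoxy-2,3-dihydro-1-benzofuran-5-yl]-2-Ar-prop-2-enoic acid | COc1cc([C@H]2Oc3c(OC)cc(/C=C(/C(=O)O)c4ccc(OCc5ccccc5)c(OC)c4)cc3[C@@H]2COC(C)=O)ccc1OCc1ccccc1 | intermediate
14 | mixed anhydride of 13 with isobutyl carbonic acid | COc1cc([C@H]2Oc3c(OC)cc(/C=C(/C(=O)OC(=O)OCC(C)C)c4ccc(OCc5ccccc5)c(OC)c4)cc3[C@@H]2COC(C)=O)ccc1OCc1ccccc1 | intermediate (not isolated)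
15 | [(2S,3R)-2-Ar-5-[(1E)-2-Ar-3-hydroxyprop-1-en-1-yl]-7-methoxy-2,3-dihydro-1-benzofuran-3-yl]methyl acetate | COc1cc([C@H]2Oc3c(OC)cc(/C=C(/CO)c4ccc(OCc5ccccc5)c(OC)c4)cc3[C@@H]2COC(C)=O)ccc1OCc1ccccc1 | intermediate (key-step precursor)
16 | [(2S,3R)-2-Ar-5-[(2R,3R)-3-Ar-3-(hydroxymethyl)oxiran-2-yl]-7-methoxy-2,3-dihydro-1-benzofuran-3-yl]methyl acetate | COc1cc([C@H]2Oc3c(OC)cc([C@H]4O[C@@]4(CO)c5ccc(OCc6ccccc6)c(OC)c5)cc3[C@@H]2COC(C)=O)ccc1OCc1ccccc1 | intermediate (key-step product)
17 | [(2S,3R)-2-Ar-5-[(1S,2R)-2-Ar-1,3-dihydroxypropyl]-7-methoxy-2,3-dihydro-1-benzofuran-3-yl]methyl acetate | COc1cc([C@H]2Oc3c(OC)cc([C@@H](O)[C@@H](CO)c4ccc(OCc5ccccc5)c(OC)c4)cc3[C@@H]2COC(C)=O)ccc1OCc1ccccc1 | intermediate (not isolated)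
18 | [(2S,3R)-5-[(1S,2R)-1,3-dihydroxy-2-(4-hydroxy-3-methoxyphenyl)propyl]-2-(4-hydroxy-3-methoxyphenyl)-7-methoxy-2,3-dihydro-1-benzofuran-3-yl]methyl acetate | COc1cc([C@H]2Oc3c(OC)cc([C@@H](O)[C@@H](CO)c4ccc(O)c(OC)c4)cc3[C@@H]2COC(C)=O)ccc1O | intermediate
19 | (1S,2R)-1-[(2S,3R)-2-(4-hydroxy-3-methoxyphenyl)-3-(hydroxymethyl)-7-methoxy-2,3-dihydro-1-benzofuran-5-yl]-2-(4-hydroxy-3-methoxyphenyl)propane-1,3-diol | COc1cc([C@H]2Oc3c(OC)cc([C@@H](O)[C@@H](CO)c4ccc(O)c(OC)c4)cc3[C@@H]2CO)ccc1O | target

**Count**

Total steps: 11. Longest linear sequence: 11 steps (1 → 19); 5 and 11 enter as purchased building blocks.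

**Steps most likely to fail**

Step 10. The oxirane may be cleaved at the wrong benzylic carbon (C-alpha instead of C-beta). Inversion may be incomplete if an open benzylic cation or a quinone-methide-type pathway intervenes once the phenol is unmasked. The longer debenzylation phase may over-reduce the product (loss of the benzylic hydroxyl, opening of the dihydrofuran ring). The fallback sets the two side-chain centres by an auxiliary-controlled aldol reaction instead of through the oxirane; it sets out from 10 and 11 and returns at 19. Aldehyde 10 is acetylated (Ac2O, pyridine) and 12 is this time isolated. Acid 11 is coupled through its pivaloyl mixed anhydride with lithiated (4S)-4-benzyl-1,3-oxazolidin-2-one to give the imide (4S)-4-benzyl-3-(Ar-acetyl)-1,3-oxazolidin-2-one F1. Its boron enolate (Bu2BOTf, i-Pr2NEt, CH2Cl2, −78 °C) adds to 12 in an Evans syn-aldol reaction to give the adduct [(2S,3R)-2-Ar-5-[(1S,2S)-2-Ar-3-[(4S)-4-benzyl-2-oxo-1,3-oxazolidin-3-yl]-1-hydroxy-3-oxopropyl]-7-methoxy-2,3-dihydro-1-benzofuran-3-yl]methyl acetate F2, which has the spatial arrangement of the target at C-alpha and C-beta. LiBH4 (THF–MeOH) removes the auxiliary and the acetate reductively and gives the dibenzyl ether (1S,2R)-1-[(2S,3R)-2-Ar-3-(hydroxymethyl)-7-methoxy-2,3-dihydro-1-benzofuran-5-yl]-2-Ar-propane-1,3-diol F3. Plain hydrogenolysis of the two benzyl ethers (H2, Pd/C, EtOAc–EtOH) then gives 19.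

Step 9. The electron-rich oxirane may be opened at a benzylic carbon by titanium-bound alkoxide or hydroperoxide during reaction or work-up, oxygen transfer to the hindered trisubstituted alkene may be slow, and face selectivity may erode. The fallback goes from 15 to 16 by a Shi epoxidation, which is metal-free and basic, so the product never meets a Lewis acid. Conditions would be the D-fructose-derived ketone 1,2:4,5-di-O-isopropylidene-β-D-erythro-2,3-hexodiulo-2,6-pyranose (30 mol %), KHSO5 (as 2KHSO5·KHSO4·K2SO4), K2CO3, Bu4NHSO4, MeCN–dimethoxymethane–aqueous buffer (pH about 10.5), 0 °C. The spiro transition-state model predicts that this ketone oxidises the same face as D-(−)-tartrate for an E-configured trisubstituted alkene; if it does not, the ketone of the L series is used. No new compound is formed.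

Step 4. The electron-rich 2-aryl group may migrate instead of the ring A carbon, the flavanone may be dehydrogenated to the flavone, and acid may open the pyranone ring and erode the C2 configuration. The fallback replaces the oxidative rearrangement by a Wolff ring contraction; it sets out from 6 and returns at 7. Flavanone 6 is trifluoroacetylated at C3 (LiN(SiMe3)2, CF3CO2CH2CF3, THF, −78 °C) to give (2S)-2-Ar-6-bromo-8-methoxy-3-(trifluoroacetyl)-2,3-dihydro-4H-chromen-4-one F4. Detrifluoroacetylative diazo transfer (MsN3, Et3N, MeCN–H2O) gives (2R)-2-Ar-6-bromo-3-diazo-8-methoxy-2,3-dihydro-4H-chromen-4-one F5, whose descriptor differs from that of 6 only through the priority change. Irradiation in MeOH causes the ring A carbon to migrate to the carbene carbon, the ketene is trapped by methanol, and brief equilibration with DBU gives the trans ester 7.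

**Further compounds**

F1 | step 10 | (4S)-4-benzyl-3-{[4-(benzyloxy)-3-methoxyphenyl]acetyl}-1,3-oxazolidin-2-one | COc1cc(CC(=O)N2[C@@H](Cc3ccccc3)COC2=O)ccc1OCc1ccccc1
F2 | step 10 | [(2S,3R)-2-Ar-5-[(1S,2S)-2-Ar-3-[(4S)-4-benzyl-2-oxo-1,3-oxazolidin-3-yl]-1-hydroxy-3-oxopropyl]-7-methoxy-2,3-dihydro-1-benzofuran-3-yl]methyl acetate | COc1cc([C@H]2Oc3c(OC)cc([C@@H](O)[C@@H](C(=O)N4[C@@H](Cc5ccccc5)COC4=O)c4ccc(OCc5ccccc5)c(OC)c4)cc3[C@@H]2COC(C)=O)ccc1OCc1ccccc1
F3 | step 10 | (1S,2R)-1-[(2S,3R)-2-Ar-3-(hydroxymethyl)-7-methoxy-2,3-dihydro-1-benzofuran-5-yl]-2-Ar-propane-1,3-diol | COc1cc([C@H]2Oc3c(OC)cc([C@@H](O)[C@@H](CO)c4ccc(OCc5ccccc5)c(OC)c4)cc3[C@@H]2CO)ccc1OCc1ccccc1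
F0 | step 9 | none | none
F4 | step 4 | (2S)-2-Ar-6-bromo-8-methoxy-3-(trifluoroacetyl)-2,3-dihydro-4H-chromen-4-one (C3 unassigned) | O=C1C(C(=O)C(F)(F)F)[C@@H](c2ccc(OCc3ccccc3)c(OC)c2)Oc2c(OC)cc(Br)cc12
F5 | step 4 | (2R)-2-Ar-6-bromo-3-diazo-8-methoxy-2,3-dihydro-4H-chromen-4-one | O=C1C(=[N+]=[N-])[C@@H](c2ccc(OCc3ccccc3)c(OC)c2)Oc2c(OC)cc(Br)cc12
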